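The route rests on disconnecting the bond between the furan α‑carbon and the hydroquinone ring. In the furan ring of the target, the oxygen‑bound carbon that carries the aryl group is, in the precursor, the free C5–H of a 3‑substituted furan. Nothing flanks it, whereas the other α‑position (C2) sits beside the branched side chain. A carboxylate‑assisted palladium‑catalysed C–H arylation with a bis‑silylated bromohydroquinone joins the two halves in one operation, with the ester, both alkenes and the (S) centre already in place. The precursor is the (S)‑senecioate of 1‑(furan‑3‑yl)‑4‑methylpent‑3‑en‑1‑ol, made by Brown allylation, cross‑metathesis and acylation.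

Key step: step 5

Assumption: commercial (−)‑Ipc2B(allyl) is taken to be the reagent derived from (+)‑α‑pinene, which delivers allyl to the Si face of aromatic aldehydes.

Step 1
Reactants: 1 furan‑3‑carbaldehyde
Product: 3 (S)‑1‑(furan‑3‑yl)but‑3‑en‑1‑ol, via borinate ester 2 (not isolated)
Conditions: (−)‑Ipc2B(allyl) (1.2 equiv), Et2O, −78 °C; then 3 M NaOH, 30% H2O2, 0 °C to rt
Reagents that add atoms: (−)‑B‑allyldiisopinocampheylborane, C=CCB([C@@H]1C[C@@H]2C[C@H]([C@H]1C)C2(C)C)[C@@H]1C[C@@H]2C[C@H]([C@H]1C)C2(C)C
Why: Brown asymmetric allylboration proceeds through a closed chair‑like six‑membered transition state in which the isopinocampheyl groups leave only the Si face of the formyl group open, so the new carbinol centre should form as (S) (furyl outranks allyl), and oxidative work‑up releases the alcohol from borinate 2.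

Step 2
Reactants: 3 (S)‑1‑(furan‑3‑yl)but‑3‑en‑1‑ol; 4 2‑methylbut‑2‑ene
Product: 5 (S)‑1‑(furan‑3‑yl)‑4‑methylpent‑3‑en‑1‑ol
Conditions: second‑generation Grubbs catalyst RuCl2(=CHPh)(H2IMes)(PCy3) (5 mol %), 2‑methylbut‑2‑ene (large excess)/CH2Cl2, 35 °C, sealed vessel
Reagents that add atoms: none
Why: Olefin cross‑metathesis exchanges the terminal methylene of the monosubstituted alkene for the isopropylidene unit of the excess trisubstituted alkene, an established allyl‑to‑prenyl conversion that creates no E/Z issue and leaves the furan, the free hydroxyl and the stereocentre untouched.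

Step 3
Reactants: 5 (S)‑1‑(furan‑3‑yl)‑4‑methylpent‑3‑en‑1‑ol; 6 3‑methylbut‑2‑enoyl chloride
Product: 7 (S)‑1‑(furan‑3‑yl)‑4‑methylpent‑3‑en‑1‑yl 3‑methylbut‑2‑enoate
Conditions: pyridine (3 equiv), CH2Cl2, 0 °C to rt; NaHCO3 work‑up
Reagents that add atoms: none
Why: O‑Acylation (nucleophilic acyl substitution) of the secondary alcohol leaves the C–O bond of the stereocentre intact, so the configuration is retained, and pyridine is used instead of a trialkylamine so that γ‑deprotonation of the acyl donor to a vinylketene, which would give the deconjugated ester, is held back.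

Step 4
Reactants: 8 2‑bromobenzene‑1,4‑diol
Product: 9 2‑bromo‑1,4‑bis(triisopropylsilyloxy)benzene
Conditions: TIPSCl (2.4 equiv), imidazole (5 equiv), DMF, rt to 40 °C
Reagents that add atoms: triisopropylsilyl chloride, CC(C)[Si](Cl)(C(C)C)C(C)C
Why: Imidazole‑promoted silylation (silyl ether formation) of both phenols gives bulky aryl silyl ethers that should withstand a carboxylate base at 100 °C and later fall off with fluoride at 0 °C, and the group ortho to bromine adds steric bias for the coupling.

Step 5
Reactants: 7 (S)‑1‑(furan‑3‑yl)‑4‑methylpent‑3‑en‑1‑yl 3‑methylbut‑2‑enoate (1.0 equiv); 9 2‑bromo‑1,4‑bis(triisopropylsilyloxy)benzene (1.3 equiv)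
Product: 10 (S)‑1‑{5‑[2,5‑bis(triisopropylsilyloxy)phenyl]furan‑3‑yl}‑4‑methylpent‑3‑en‑1‑yl 3‑methylbut‑2‑enoate
Conditions: Pd(OAc)2 (5 mol %), PCy3·HBF4 (10 mol %), potassium pivalate (2.5 equiv), degassed DMA, 100 °C, argon
Reagents that add atoms: none
Why: The C–Br bond of 9 adds oxidatively to zerovalent palladium formed from Pd(OAc)2 and PCy3, pivalate replaces bromide and removes the C5–H of furan 7 in a concerted metalation–deprotonation through a six‑membered transition state while the Pd–C5 bond forms, and reductive elimination then forges the C5–aryl bond and regenerates zerovalent palladium. The closest known reaction type is the carboxylate‑assisted palladium‑catalysed direct arylation of furans and thiophenes with aryl bromides. No ring is closed and no stereocentre is created; the (S) carbinol centre is a spectator that the weak carboxylate base should neither deprotonate nor ionise. The step needs C5 over C2 selectivity between the two α C–H bonds and mono‑ over diarylation: C2 is flanked by the branched 1‑acyloxyalkyl group at C3, and the arylpalladium species carries an ortho triisopropylsilyloxy group and a bulky phosphine, so metalation should occur at the unhindered C5–H, while the β C4–H is intrinsically far less reactive. The two trisubstituted alkenes are poor Heck acceptors and the conjugated ester is inert, so the arylpalladium intermediate should be consumed by the furan alone.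

Step 6
Reactants: 10 (S)‑1‑{5‑[2,5‑bis(triisopropylsilyloxy)phenyl]furan‑3‑yl}‑4‑methylpent‑3‑en‑1‑yl 3‑methylbut‑2‑enoate
Product: 11 (S)‑1‑[5‑(2,5‑dihydroxyphenyl)furan‑3‑yl]‑4‑methylpent‑3‑en‑1‑yl 3‑methylbut‑2‑enoate
Conditions: Bu4NF (2.5 equiv), AcOH (2.5 equiv), THF, 0 °C, argon; degassed aqueous NH4Cl work‑up
Reagents that add atoms: none
Why: Fluoride‑induced cleavage of the two aryl silyl ethers (desilylation) is fast at 0 °C, and acetic acid protonates the phenoxides as they form, so the ester should not be transesterified, the hydroquinone should not be oxidised and the stereocentre stays untouched.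

Compound list
1 | furan‑3‑carbaldehyde | O=Cc1ccoc1 | starting material
2 | (S)‑1‑(furan‑3‑yl)but‑3‑en‑1‑yl diisopinocampheylborinate | C=CC[C@H](OB([C@@H]1C[C@@H]2C[C@H]([C@H]1C)C2(C)C)[C@@H]1C[C@@H]2C[C@H]([C@H]1C)C2(C)C)c1ccoc1 | intermediate
3 | (S)‑1‑(furan‑3‑yl)but‑3‑en‑1‑ol | C=CC[C@H](O)c1ccoc1 | intermediate
4 | 2‑methylbut‑2‑ene | CC=C(C)C | starting material
5 | (S)‑1‑(furan‑3‑yl)‑4‑methylpent‑3‑en‑1‑ol | CC(C)=CC[C@H](O)c1ccoc1 | intermediate
6 | 3‑methylbut‑2‑enoyl chloride | CC(C)=CC(=O)Cl | starting material
7 | (S)‑1‑(furan‑3‑yl)‑4‑methylpent‑3‑en‑1‑yl 3‑methylbut‑2‑enoate | CC(C)=CC[C@H](OC(=O)C=C(C)C)c1ccoc1 | intermediate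
8 | 2‑bromobenzene‑1,4‑diol | Oc1ccc(O)c(Br)c1 | starting material
9 | 2‑bromo‑1,4‑bis(triisopropylsilyloxy)benzene | CC(C)[Si](Oc1ccc(O[Si](C(C)C)(C(C)C)C(C)C)c(Br)c1)(C(C)C)C(C)C | intermediate
10 | (S)‑1‑{5‑[2,5‑bis(triisopropylsilyloxy)phenyl]furan‑3‑yl}‑4‑methylpent‑3‑en‑1‑yl 3‑methylbut‑2‑enoate | CC(C)=CC[C@H](OC(=O)C=C(C)C)c1coc(-c2cc(O[Si](C(C)C)(C(C)C)C(C)C)ccc2O[Si](C(C)C)(C(C)C)C(C)C)c1 | intermediate
11 | (S)‑1‑[5‑(2,5‑dihydroxyphenyl)furan‑3‑yl]‑4‑methylpent‑3‑en‑1‑yl 3‑methylbut‑2‑enoate | CC(C)=CC[C@H](OC(=O)C=C(C)C)c1coc(-c2cc(O)ccc2O)c1 | target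

Total step count: 6. Longest linear sequence: 5 steps (steps 1, 2, 3, 5, 6); step 4 is a one‑step side branch.

Steps most likely to fail

Step 5. Metalation may not discriminate cleanly between the two furan α C–H bonds, a second arylation may follow, oxidative addition of the hindered electron‑rich bromide may be slow, and the furylic ester may ionise or eliminate at the temperature the C–H cleavage needs. The fallback separates site selection from bond formation and runs at lower temperature. From 7, iridium‑catalysed C–H borylation ([Ir(OMe)(cod)]2, 4,4'‑di‑tert‑butyl‑2,2'‑bipyridine, B2pin2, hexane, 25 °C) is sterically governed and should functionalise the unhindered α‑position, giving (S)‑4‑methyl‑1‑[5‑(4,4,5,5‑tetramethyl‑1,3,2‑dioxaborolan‑2‑yl)furan‑3‑yl]pent‑3‑en‑1‑yl 3‑methylbut‑2‑enoate F1. Suzuki–Miyaura coupling of this boronate with bromide 9 (PdCl2(dppf), K3PO4, dioxane/H2O, 60 °C) returns to the route at 10.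

Step 6. The liberated electron‑rich hydroquinone may be oxidised by air during fluoride treatment, work‑up and chromatography, and basic fluoride or phenoxide may attack the ester. The fallback purifies at the quinone oxidation level. From 10, desilylation as above is followed, without isolating the hydroquinone, by Ag2O in Et2O, which should convert all material into the stable quinone (S)‑1‑[5‑(3,6‑dioxocyclohexa‑1,4‑dien‑1‑yl)furan‑3‑yl]‑4‑methylpent‑3‑en‑1‑yl 3‑methylbut‑2‑enoate F2, which is purified on silica. Shaking its EtOAc solution with aqueous Na2S2O4 under argon reduces it and rejoins the route at 11.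

Step 3. The acyl donor may lose a γ‑proton and react as a vinylketene, giving the deconjugated 3‑methylbut‑3‑enoate, and the HCl released may ionise the furylic alcohol. The fallback builds the conjugated double bond last. From 5, carbodiimide coupling with diethylphosphonoacetic acid (EDC·HCl, DMAP, CH2Cl2, 0 °C) gives (S)‑1‑(furan‑3‑yl)‑4‑methylpent‑3‑en‑1‑yl 2‑(diethoxyphosphoryl)acetate F3. Horner–Wadsworth–Emmons olefination of this phosphonate with acetone (NaH, THF, 0 °C to rt) returns to the route at 7.

Further compounds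
F1 | step 5 | (S)‑4‑methyl‑1‑[5‑(4,4,5,5‑tetramethyl‑1,3,2‑dioxaborolan‑2‑yl)furan‑3‑yl]pent‑3‑en‑1‑yl 3‑methylbut‑2‑enoate | CC(C)=CC[C@H](OC(=O)C=C(C)C)c1coc(B2OC(C)(C)C(C)(C)O2)c1
F2 | step 6 | (S)‑1‑[5‑(3,6‑dioxocyclohexa‑1,4‑dien‑1‑yl)furan‑3‑yl]‑4‑methylpent‑3‑en‑1‑yl 3‑methylbut‑2‑enoate | CC(C)=CC[C@H](OC(=O)C=C(C)C)c1coc(C2=CC(=O)C=CC2=O)c1
F3 | step 3 | (S)‑1‑(furan‑3‑yl)‑4‑methylpent‑3‑en‑1‑yl 2‑(diethoxyphosphoryl)acetate | CC(C)=CC[C@H](OC(=O)CP(=O)(OCC)OCC)c1ccoc1
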